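Ring labels: ring A has the D-side bridge at C1, OH at C3 and C4, and the aryloxy oxygen at C5. Ring B is the para-phenylene (O at C1, bridge at C4). Ring C has the B-side bridge at C1, the aryloxy oxygen at C2, and OH at C3 and C4. Ring D is the ortho-phenylene.
Enabling feature: the oxygen on ring A C5 is bonded directly to ring B C1, an unhindered carbon para to an alkyl chain. This ether is therefore the aryl benzoate A(C5)–O–C(=O)–B(C1) with its carbonyl carbon deleted.
Retrosynthetic cuts, in order: four O–H back to O–CH3; CO re-inserted into the O–C1(ring B) bond (17- to 18-membered ring); the lactone acyl C–O bond; the D–A ethylene bridge (as C=C); the ring C C2–O–ring D ether; the B–C ethylene bridge (as C=C).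
Forward order: B is joined to C (Wittig, hydrogenation), D is added through oxygen (SNAr), then A is added (Wittig, hydrogenation). The only ring formed is the macrocycle, closed as an 18-membered lactone, contracted to 17 members by loss of CO, and then demethylated.
Stereochemistry: the target has no stereocentre and no alkene, and hydrogenation erases the geometry of both olefination products.

Key step: step 12

Remark: both olefination products are drawn without alkene geometry. Mixtures of isomers are expected, and both isomers lead to the same bibenzyl.

Step 1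
Reactants: 1 2-hydroxy-3,4-dimethoxybenzaldehyde
Product: 2 2-(benzyloxy)-3,4-dimethoxybenzaldehyde
Conditions: BnBr, K2CO3, DMF, 60 °C
Reagents that add atoms: benzyl bromide, BrCc1ccccc1
Why: Williamson etherification masks the chelated phenol so that it cannot quench the ylide of the next step, and the benzyl group is removed later by the hydrogenation of step 3 without a separate deprotection.

Step 2
Reactants: 2 2-(benzyloxy)-3,4-dimethoxybenzaldehyde; 3 [4-(methoxycarbonyl)benzyl]triphenylphosphonium bromide
Product: 5 methyl 4-{2-[2-(benzyloxy)-3,4-dimethoxyphenyl]ethenyl}benzoate (E/Z mixture), via ring B ylide 4 (not isolated)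
Conditions: K2CO3, 18-crown-6 (cat.), CH2Cl2, reflux
Reagents that add atoms: none
Why: Wittig olefination, in which the para ester makes the benzylic C–H of 3 acidic enough for solid K2CO3 under crown-ether phase transfer, a base too mild to harm the methyl ester.

Step 3
Reactants: 5 methyl 4-{2-[2-(benzyloxy)-3,4-dimethoxyphenyl]ethenyl}benzoate
Product: 6 methyl 4-[2-(2-hydroxy-3,4-dimethoxyphenyl)ethyl]benzoate
Conditions: H2 (1 atm), 10% Pd/C, EtOAc–MeOH, rt
Reagents that add atoms: none
Why: Catalytic hydrogenation saturates the stilbene and hydrogenolyses the benzyl ether in one operation, while the methyl ester and the aryl methyl ethers are inert.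

Step 4
Reactants: 6 methyl 4-[2-(2-hydroxy-3,4-dimethoxyphenyl)ethyl]benzoate; 7 2-fluorobenzaldehyde
Product: 8 methyl 4-{2-[2-(2-formylphenoxy)-3,4-dimethoxyphenyl]ethyl}benzoate
Conditions: K2CO3, dry DMF, 120 °C
Reagents that add atoms: none
Why: Nucleophilic aromatic substitution by addition–elimination, in which the ortho formyl group stabilises the Meisenheimer adduct and fluoride is the best leaving group, so the phenoxide of 6 forms the ring C–O–ring D ether and leaves one aldehyde as the only site for the next olefination.

Step 5
Reactants: 9 3-hydroxy-4,5-dimethoxybenzaldehyde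
Product: 10 3-(benzyloxy)-4,5-dimethoxybenzaldehyde
Conditions: BnBr, K2CO3, DMF, rt
Reagents that add atoms: benzyl bromide, BrCc1ccccc1
Why: Williamson etherification protects the ring A phenol that will later become the lactone and ether oxygen, with a group that the hydrogenation of step 9 removes.

Step 6
Reactants: 10 3-(benzyloxy)-4,5-dimethoxybenzaldehyde
Product: 11 [3-(benzyloxy)-4,5-dimethoxyphenyl]methanol
Conditions: NaBH4, MeOH, 0 °C
Reagents that add atoms: none
Why: Borohydride reduction of an aromatic aldehyde in a molecule with no other reducible group.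

Step 7
Reactants: 11 [3-(benzyloxy)-4,5-dimethoxyphenyl]methanol
Product: 12 [3-(benzyloxy)-4,5-dimethoxybenzyl]triphenylphosphonium bromide
Conditions: PPh3·HBr, MeCN, reflux
Reagents that add atoms: triphenylphosphine hydrobromide, [Br-].c1ccc(cc1)[PH+](c1ccccc1)c1ccccc1
Why: Direct phosphonium salt formation from an electron-rich benzylic alcohol, in which protonation and loss of water give a benzylic electrophile that PPh3 captures, and the aryl benzyl ether tolerates this buffered acid.

Step 8
Reactants: 8 methyl 4-{2-[2-(2-formylphenoxy)-3,4-dimethoxyphenyl]ethyl}benzoate; 12 [3-(benzyloxy)-4,5-dimethoxybenzyl]triphenylphosphonium bromide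
Product: 14 methyl 4-{2-[2-(2-{2-[3-(benzyloxy)-4,5-dimethoxyphenyl]ethenyl}phenoxy)-3,4-dimethoxyphenyl]ethyl}benzoate (E/Z mixture), via ring A ylide 13 (not isolated)
Conditions: K2CO3, 18-crown-6 (cat.), CH2Cl2, reflux
Reagents that add atoms: none
Why: Wittig olefination of the only aldehyde present with a semi-stabilised benzylic ylide, under carbonate and crown-ether conditions that are routine for alkoxybenzyl phosphonium salts and leave the methyl ester intact.

Step 9
Reactants: 14 methyl 4-{2-[2-(2-{2-[3-(benzyloxy)-4,5-dimethoxyphenyl]ethenyl}phenoxy)-3,4-dimethoxyphenyl]ethyl}benzoate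
Product: 15 methyl 4-{2-[2-(2-{2-[3-hydroxy-4,5-dimethoxyphenyl]ethyl}phenoxy)-3,4-dimethoxyphenyl]ethyl}benzoate (seco phenol ester)
Conditions: H2 (1 atm), 10% Pd/C, EtOAc–MeOH, rt
Reagents that add atoms: none
Why: Catalytic hydrogenation sets the second ethylene bridge and frees the ring A phenol by benzyl hydrogenolysis in the same flask, while the diaryl ether, ester and methyl ethers are unreactive.

Step 10
Reactants: 15 seco phenol ester
Product: 16 4-{2-[2-(2-{2-[3-hydroxy-4,5-dimethoxyphenyl]ethyl}phenoxy)-3,4-dimethoxyphenyl]ethyl}benzoic acid (seco hydroxy acid)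
Conditions: LiOH, THF–MeOH–H2O, 40 °C; then 1 M HCl
Reagents that add atoms: lithium hydroxide, [Li+].[OH-]
Why: Saponification of an unhindered methyl benzoate by acyl-oxygen cleavage, with all ether linkages stable to aqueous base.

Step 11
Reactants: 16 seco hydroxy acid
Product: 18 18-membered aryl benzoate macrolactone (ring A C5–O–C(=O)–ring B C1), via mixed anhydride 17 (not isolated)
Conditions: 2,4,6-Cl3C6H2COCl, Et3N, THF, rt; then syringe-pump addition to DMAP, toluene, 90 °C (final 1 mM)
Reagents that add atoms: none
Why: Yamaguchi macrolactonisation, in which the carboxylate is activated as the hindered mixed anhydride, DMAP transfers the ring B acyl group to the ring A phenol, and slow addition at high dilution together with the turn imposed by the ortho-linked C–O–D unit favours the 18-membered ring over oligomers.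

Step 12
Reactants: 18 18-membered aryl benzoate macrolactone
Product: 19 tetra-O-methyl ether of the target (17-membered bis(diaryl ether) macrocycle)
Conditions: Ni(cod)2 (20 mol %), 3,4-bis(dicyclohexylphosphino)thiophene (dcypt, 40 mol %), K3PO4 (1.5 equiv), toluene (5 mM), 150 °C, sealed vessel with large argon headspace
Reagents that add atoms: none
Why: Proposed new method: zerovalent nickel carrying the electron-rich chelating diphosphine should insert into the acyl C–O bond of the aryl benzoate to give a 19-membered acyl–nickel–aryloxide metallacycle, the carbonyl then migrates to the metal and leaves as CO, and the resulting 18-membered aryl–aryloxide complex of divalent nickel reductively eliminates to join ring B C1 to the oxygen on ring A C5. The closest known reaction type is the decarbonylative etherification of aryl azinecarboxylates catalysed by Ni(cod)2 or Pd(OAc)2 with dcypt, which has not been shown for a benzoate lacking the ring nitrogen or inside a macrolactone, although insertion and CO loss from plain phenyl benzoates are established with nickel–phosphine systems in decarbonylative C–C, C–B and C–N couplings, so only the final C–O reductive elimination is untested. The 17-membered ring arises by contraction of the preformed 18-membered ring (deletion of one ring atom) and not by end-to-end cyclisation, both partners staying on the same nickel atom, and the 5 mM dilution disfavours aryloxide exchange between nickel centres that would lead to dimers. No stereocentre is created. The selectivity required is cleavage of the acyl C–O bond rather than the aryl C–O bond of the ester, the C–O–D diaryl ether or the four methyl ethers, and it rests on the ester being the only C–O bond activated by a carbonyl group, with no hydride or organometallic partner present to make insertion into an ether bond productive. Nickel is preferred to palladium because palladium with this ligand is known to shift aryl ester groups to the neighbouring ring carbon, and the high loading and large headspace offset binding of the catalyst by liberated CO.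

Step 13
Reactants: 19 tetra-O-methyl ether of the target
Product: 21 CNP0114693.0 (target tetraphenol), via bis(bromodioxaborole) 20 (not isolated)
Conditions: BBr3 (10 equiv), CH2Cl2, −78 °C to rt, argon; then ice-water
Reagents that add atoms: none
Why: Lewis acid-mediated aryl methyl ether cleavage, in which boron binds each methoxy oxygen and bromide attacks the methyl carbon, whereas the two diaryl ethers offer no sp3 carbon for attack and survive, and hydrolysis of the catechol boron esters on work-up frees the four phenols.

Compound list
1 | 2-hydroxy-3,4-dimethoxybenzaldehyde | COc1ccc(C=O)c(O)c1OC | starting material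
2 | 2-(benzyloxy)-3,4-dimethoxybenzaldehyde | COc1ccc(C=O)c(OCc2ccccc2)c1OC | intermediate
3 | [4-(methoxycarbonyl)benzyl]triphenylphosphonium bromide | [Br-].COC(=O)c1ccc(C[P+](c2ccccc2)(c2ccccc2)c2ccccc2)cc1 | starting material
4 | ring B ylide, methyl 4-[(triphenylphosphoranylidene)methyl]benzoate | COC(=O)c1ccc(C=P(c2ccccc2)(c2ccccc2)c2ccccc2)cc1 | intermediate
5 | methyl 4-{2-[2-(benzyloxy)-3,4-dimethoxyphenyl]ethenyl}benzoate (E/Z mixture) | COC(=O)c1ccc(C=Cc2ccc(OC)c(OC)c2OCc2ccccc2)cc1 | intermediate
6 | methyl 4-[2-(2-hydroxy-3,4-dimethoxyphenyl)ethyl]benzoate | COC(=O)c1ccc(CCc2ccc(OC)c(OC)c2O)cc1 | intermediate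
7 | 2-fluorobenzaldehyde | O=Cc1ccccc1F | starting material
8 | methyl 4-{2-[2-(2-formylphenoxy)-3,4-dimethoxyphenyl]ethyl}benzoate | COC(=O)c1ccc(CCc2ccc(OC)c(OC)c2Oc2ccccc2C=O)cc1 | intermediate
9 | 3-hydroxy-4,5-dimethoxybenzaldehyde | COc1cc(C=O)cc(O)c1OC | starting material
10 | 3-(benzyloxy)-4,5-dimethoxybenzaldehyde | COc1cc(C=O)cc(OCc2ccccc2)c1OC | intermediate
11 | [3-(benzyloxy)-4,5-dimethoxyphenyl]methanol | COc1cc(CO)cc(OCc2ccccc2)c1OC | intermediate
12 | [3-(benzyloxy)-4,5-dimethoxybenzyl]triphenylphosphonium bromide | [Br-].COc1cc(C[P+](c2ccccc2)(c2ccccc2)c2ccccc2)cc(OCc2ccccc2)c1OC | intermediate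
13 | ring A ylide, [3-(benzyloxy)-4,5-dimethoxybenzylidene]triphenylphosphorane | COc1cc(C=P(c2ccccc2)(c2ccccc2)c2ccccc2)cc(OCc2ccccc2)c1OC | intermediate
14 | methyl 4-{2-[2-(2-{2-[3-(benzyloxy)-4,5-dimethoxyphenyl]ethenyl}phenoxy)-3,4-dimethoxyphenyl]ethyl}benzoate (E/Z mixture) | COC(=O)c1ccc(CCc2ccc(OC)c(OC)c2Oc2ccccc2C=Cc2cc(OC)c(OC)c(OCc3ccccc3)c2)cc1 | intermediate
15 | seco phenol ester | COC(=O)c1ccc(CCc2ccc(OC)c(OC)c2Oc2ccccc2CCc2cc(O)c(OC)c(OC)c2)cc1 | intermediate
16 | seco hydroxy acid | OC(=O)c1ccc(CCc2ccc(OC)c(OC)c2Oc2ccccc2CCc2cc(O)c(OC)c(OC)c2)cc1 | intermediate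
17 | mixed anhydride of 16 with 2,4,6-trichlorobenzoic acid | O=C(OC(=O)c1c(Cl)cc(Cl)cc1Cl)c1ccc(CCc2ccc(OC)c(OC)c2Oc2ccccc2CCc2cc(O)c(OC)c(OC)c2)cc1 | intermediate
18 | 18-membered aryl benzoate macrolactone | COc1cc2cc(c1OC)OC(=O)c1ccc(cc1)CCc1ccc(OC)c(OC)c1Oc1ccccc1CC2 | intermediate
19 | tetra-O-methyl ether of the target | COc1cc2cc(c1OC)Oc1ccc(cc1)CCc1ccc(OC)c(OC)c1Oc1ccccc1CC2 | intermediate
20 | bis(2-bromo-1,3,2-benzodioxaborole) of the target | BrB1Oc2cc3cc(c2O1)Oc1ccc(cc1)CCc1ccc2OB(Br)Oc2c1Oc1ccccc1CC3 | intermediate
21 | CNP0114693.0 | Oc1cc2cc(c1O)Oc1ccc(cc1)CCc1ccc(O)c(O)c1Oc1ccccc1CC2 | target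

Total step count: 13.
Longest linear sequence: 10 steps (steps 1–4 and 8–13, from 1). Steps 5–7 form a three-step side branch from 9.

Steps most likely to fail

1. Step 12.
- **Risk:** After insertion and CO loss, C–O reductive elimination from an aryl group that is not electron-poor may be too slow. The aryl–nickel bond could then be lost by protonation, aryloxide could exchange between metal centres and give oligomers, and liberated CO could deactivate the catalyst.
- **Fallback (known chemistry):** CO removal and ether formation are carried out as separate operations.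
- Starting from 18, nickel-catalysed decarbonylative borylation of the aryl ester is applied. The conditions are B2pin2, Ni(cod)2 with a trialkylphosphine or N-heterocyclic carbene ligand, and dioxane at 160 °C. This reaction type is established for phenyl benzoates.
- The borylation opens the ring and, after aqueous work-up, should give the seco phenol pinacol boronate F1.
- Exchange of the pinacol onto excess methylboronic acid (dilute HCl, acetone–water, evaporation) should give the seco phenol boronic acid F2.
- Chan–Lam macrocyclisation (Cu(OAc)2, pyridine, Et3N, 4 Å sieves, air, CH2Cl2, 1 mM) forms the same ring A O–ring B C1 bond and rejoins the route at 19.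

2. Step 11.
- **Risk:** Intermolecular acylation may outrun ring closure and give dimers and oligomers. The phenol may also be acylated at the trichlorobenzoyl carbonyl of the mixed anhydride.
- **Fallback:** the ester is made intermolecularly and the 18-membered ring is closed at the D–A bridge instead.
- Starting from 8, saponification (LiOH, THF–H2O) should give the aldehyde acid F3.
- Carbodiimide esterification of F3 with unprotected 9 (EDC·HCl, DMAP, CH2Cl2) should give the dialdehyde aryl ester F4.
- Intramolecular McMurry coupling with low-valent titanium (TiCl4, Zn, pyridine, THF, reflux, slow addition) closes the ring as the macrocyclic stilbene lactone F5.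
- Hydrogenation of F5 (H2, Pd/C, EtOAc) rejoins the route at 18.

3. Step 4.
- **Risk:** The phenoxide is flanked by two ortho substituents and may add too slowly to the fluoroarene. Prolonged heating could then cleave the methyl ester through attack by phenoxide or carbonate.
- **Fallback:** the mechanism is changed from addition–elimination to copper-catalysed Ullmann-type coupling.
- Starting from 6, commercial 2-bromobenzaldehyde is coupled with CuI, picolinic acid and K3PO4 in DMSO at 90 °C. This catalyst system was developed for hindered phenols and ortho-substituted halides.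
- The coupling rejoins the route directly at 8 and makes no new compound.

Further compounds
F1 | step 12 | seco phenol pinacol boronate (ring B C1–Bpin, ring A C5–OH) | CC1(C)OB(OC1(C)C)c1ccc(CCc2ccc(OC)c(OC)c2Oc2ccccc2CCc2cc(O)c(OC)c(OC)c2)cc1
F2 | step 12 | seco phenol boronic acid | OB(O)c1ccc(CCc2ccc(OC)c(OC)c2Oc2ccccc2CCc2cc(O)c(OC)c(OC)c2)cc1
F3 | step 11 | aldehyde acid, 4-{2-[2-(2-formylphenoxy)-3,4-dimethoxyphenyl]ethyl}benzoic acid | OC(=O)c1ccc(CCc2ccc(OC)c(OC)c2Oc2ccccc2C=O)cc1
F4 | step 11 | dialdehyde aryl ester, 5-formyl-2,3-dimethoxyphenyl ester of F3 | COc1cc(C=O)cc(OC(=O)c2ccc(CCc3ccc(OC)c(OC)c3Oc3ccccc3C=O)cc2)c1OC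
F5 | step 11 | macrocyclic stilbene lactone (alkene geometry not defined) | COc1cc2cc(c1OC)OC(=O)c1ccc(cc1)CCc1ccc(OC)c(OC)c1Oc1ccccc1C=C2
F0 | step 4 | none | none
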